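**Retrosynthetic overview**

- The route rests on ring A (C4a, C5, C6, C7, C8, C8a): oxygen sits on C5, C7 and C8a, and the prenyl-bearing C6 lies between the C5 hydroxyl and the C7 methoxyl, the pattern of an acetate-built ring.
- Target 18 comes from 17 by freeing the 4'-phenol, and 17 from diol 16 by methylating O7; the hydrogen-bonded 5-OH is left alone.
- Ring A of 16 is cut at C7–C8 and C5–C6. This gives pyranone ester 8 (ring C with O1, C8a, C4a, the future C8 as a methyl group and the future C5 as an ester) and methyl 5-methylhex-4-enoate 13 (C7, C6 and the prenyl chain).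
- Pyranone 8 comes from tricarbonyl 6 and a one-carbon amide acetal; 6 comes from protected arylacetic acid 3 and methyl acetoacetate 4. Ester 13 comes from a Johnson–Claisen rearrangement of 9 with 10.
- Ring order: ring B is bought, ring C is closed in step 3, ring A in step 5.

Key step: step 5

Remark: the target has no stereocentre and no stereogenic double bond; chromone locants (C4a to C8a) are used for ring A atoms in open-chain intermediates as well, and 4-pyranone locants for 8.

**Step 1**
Reactants: 1 4-hydroxyphenylacetic acid
Product: 3 2-[4-(methoxymethoxy)phenyl]acetic acid, via methoxymethyl ester 2 (not isolated)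
Conditions: MOMCl (2.5 equiv), iPr2NEt, CH2Cl2, 0 °C → rt; then LiOH, THF/MeOH/H2O, rt; 1 M HCl to pH 4, 0 °C
Reagents that add atoms: chloromethyl methyl ether, COCCl; lithium hydroxide, [Li+].[OH-] (its oxygen ends in the carboxyl group)
Why: O-alkylation of the phenoxide and the carboxylate gives the doubly protected compound, and the methoxymethyl ester, an acyloxy acetal, should be saponified far faster than the aryl acetal ether, so that mild hydroxide frees only the acid.

**Step 2**
Reactants: 3 2-[4-(methoxymethoxy)phenyl]acetic acid; 4 methyl acetoacetate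
Product: 6 methyl 2-acetyl-4-[4-(methoxymethoxy)phenyl]-3-oxobutanoate, via acid chloride 5 (not isolated)
Conditions: 1-chloro-N,N,2-trimethylprop-1-en-1-amine (1.1 equiv), CH2Cl2, 0 °C → rt; then added to 4, MgCl2 (1 equiv), pyridine (2 equiv), CH2Cl2, 0 °C → rt; cold aqueous citric acid
Reagents that add atoms: none
Why: The chloroenamine makes the acid chloride without releasing HCl, so the acetal ether is safe, and the chelated magnesium enolate of the β-keto ester should be acylated at carbon (MgCl2/amine C-acylation of the Rathke type) to give the enolised tricarbonyl compound.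

**Step 3**
Reactants: 6 methyl 2-acetyl-4-[4-(methoxymethoxy)phenyl]-3-oxobutanoate
Product: 8 methyl 5-[4-(methoxymethoxy)phenyl]-2-methyl-4-oxo-4H-pyran-3-carboxylate, via enaminone 7 (not isolated)
Conditions: Me2NCH(OMe)2 (1.2 equiv), PhMe, 70 °C; then AcOH (2 equiv), 50 °C
Reagents that add atoms: N,N-dimethylformamide dimethyl acetal, COC(OC)N(C)C
Why: Aminomethylenation by the amide acetal should occur at the benzylic methylene, the only CH2 activated by both an aryl group and a carbonyl (as in the deoxybenzoin route to isoflavones), and the enol oxygen of the acetyl group then adds to the enaminone carbon and expels dimethylamine (addition–elimination), closing the 4-pyranone.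

**Step 4**
Reactants: 9 2-methylbut-3-en-2-ol; 10 trimethyl orthoacetate
Product: 13 methyl 5-methylhex-4-enoate, via mixed orthoester 11 (not isolated), via ketene acetal 12 (not isolated)
Conditions: EtCO2H (cat.), 110–135 °C, MeOH distilled off
Reagents that add atoms: none
Why: Johnson–Claisen rearrangement, in which acid-catalysed exchange and loss of methanol give the allyl ketene acetal and its [3,3]-sigmatropic shift moves the tertiary allylic oxygen into a new C–C bond; the new alkene carries two methyl groups, so no geometry has to be controlled.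

**Step 5**
Reactants: 8 methyl 5-[4-(methoxymethoxy)phenyl]-2-methyl-4-oxo-4H-pyran-3-carboxylate; 13 methyl 5-methylhex-4-enoate
Product: 16 5,7-dihydroxy-3-[4-(methoxymethoxy)phenyl]-6-(3-methylbut-2-enyl)chromen-4-one, via acylated ketone 14 (not isolated), via trione tautomer 15 (not isolated)
Conditions: LiN(iPr)2 (1.1 equiv), THF, −78 °C; 13 (1.05 equiv), −78 → 0 °C; LiN(iPr)2 (2.3 equiv), −78 °C → rt; aq NH4Cl
Reagents that add atoms: none
Why: Proposed new method: lithium diisopropylamide should remove a proton from the 2-methyl group of 8, which is vinylogous to both the ring carbonyl and the ester, and the cross-conjugated dienolate should be acylated at its exocyclic carbon by ester 13 (Claisen condensation, bond C7–C8), the released methoxide holding ketone 14 as its C8 enolate. The second charge of amide base should then remove a C6 proton to give a 1,3-dianion of the β-diketone type, whose terminal carbon attacks the neighbouring ring ester in a 6-exo-trig Dieckmann closure (bond C5–C6) held within reach by the cis C4a=C8a double bond; loss of methoxide and enolisation of trione 15 make ring A aromatic and the sequence irreversible. The closest known reaction type is the acylation of laterally lithiated ortho-toluates by esters followed by intramolecular Claisen condensation to naphthalene-1,3-diols, together with the known lateral lithiation of 2-methyl-4-pyranones, whereas the tandem on a 4-pyranone-3-carboxylate has not been shown. No stereocentre remains, since C6 of 15 becomes planar on enolisation. The step needs acylation of the dienolate at the exocyclic carbon instead of at C3 or oxygen, which the fully substituted C3 and the regain of the pyranone conjugation should favour, and carbon instead of oxygen attack on the ring ester (the isocoumarin-like enol lactone path), which the dianion and the methoxide-reversible lactone should secure; the prenyl group can end only on C6 because the O1–C8a bond is already in place when ring A forms.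

**Step 6**
Reactants: 16 5,7-dihydroxy-3-[4-(methoxymethoxy)phenyl]-6-(3-methylbut-2-enyl)chromen-4-one
Product: 17 5-hydroxy-7-methoxy-3-[4-(methoxymethoxy)phenyl]-6-(3-methylbut-2-enyl)chromen-4-one
Conditions: MeI (1.1 equiv), K2CO3 (1.2 equiv), acetone, rt → 40 °C
Reagents that add atoms: iodomethane, CI
Why: Williamson ether synthesis, in which the free and most acidic 7-hydroxyl should be alkylated while the 5-hydroxyl stays locked in its hydrogen bond to the C4 carbonyl and so should not react with one equivalent of MeI.

**Step 7**
Reactants: 17 5-hydroxy-7-methoxy-3-[4-(methoxymethoxy)phenyl]-6-(3-methylbut-2-enyl)chromen-4-one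
Product: 18 gancaonin G, 5-hydroxy-3-(4-hydroxyphenyl)-7-methoxy-6-(3-methylbut-2-enyl)chromen-4-one
Conditions: HCl (1 M in MeOH), rt → 40 °C
Reagents that add atoms: none
Why: Acid-catalysed transacetalisation of the aryl methoxymethyl ether with methanol frees the 4'-phenol, and dilute anhydrous acid at low temperature should leave the trisubstituted alkene next to the chelated 5-hydroxyl untouched.

**Compound list**

1 | 4-hydroxyphenylacetic acid | OC(=O)Cc1ccc(O)cc1 | starting material
2 | methoxymethyl 2-[4-(methoxymethoxy)phenyl]acetate | COCOC(=O)Cc1ccc(OCOC)cc1 | intermediate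
3 | 2-[4-(methoxymethoxy)phenyl]acetic acid | COCOc1ccc(CC(O)=O)cc1 | intermediate
4 | methyl acetoacetate | COC(=O)CC(C)=O | starting material
5 | 2-[4-(methoxymethoxy)phenyl]acetyl chloride | COCOc1ccc(CC(Cl)=O)cc1 | intermediate
6 | methyl 2-acetyl-4-[4-(methoxymethoxy)phenyl]-3-oxobutanoate | COC(=O)C(C(C)=O)C(=O)Cc1ccc(OCOC)cc1 | intermediate
7 | methyl 2-acetyl-5-(dimethylamino)-4-[4-(methoxymethoxy)phenyl]-3-oxopent-4-enoate | COC(=O)C(C(C)=O)C(=O)C(=CN(C)C)c1ccc(OCOC)cc1 | intermediate
8 | methyl 5-[4-(methoxymethoxy)phenyl]-2-methyl-4-oxo-4H-pyran-3-carboxylate | COC(=O)c1c(C)occ(-c2ccc(OCOC)cc2)c1=O | intermediate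
9 | 2-methylbut-3-en-2-ol | CC(C)(O)C=C | starting material
10 | trimethyl orthoacetate | COC(C)(OC)OC | starting material
11 | 3-(1,1-dimethoxyethoxy)-3-methylbut-1-ene | CC(OC)(OC)OC(C)(C)C=C | intermediate
12 | 3-(1-methoxyethenyloxy)-3-methylbut-1-ene | C=C(OC)OC(C)(C)C=C | intermediate
13 | methyl 5-methylhex-4-enoate | COC(=O)CCC=C(C)C | intermediate
14 | methyl 5-[4-(methoxymethoxy)phenyl]-2-(6-methyl-2-oxohept-5-enyl)-4-oxo-4H-pyran-3-carboxylate | COC(=O)c1c(CC(=O)CCC=C(C)C)occ(-c2ccc(OCOC)cc2)c1=O | intermediate
15 | 3-[4-(methoxymethoxy)phenyl]-6-(3-methylbut-2-enyl)-6,8-dihydrochromene-4,5,7-trione (racemic, transient) | CC(C)=CCC1C(=O)CC2=C(C1=O)C(=O)C(=CO2)c1ccc(OCOC)cc1 | intermediate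
16 | 5,7-dihydroxy-3-[4-(methoxymethoxy)phenyl]-6-(3-methylbut-2-enyl)chromen-4-one | COCOc1ccc(cc1)-c1coc2cc(O)c(CC=C(C)C)c(O)c2c1=O | intermediate
17 | 5-hydroxy-7-methoxy-3-[4-(methoxymethoxy)phenyl]-6-(3-methylbut-2-enyl)chromen-4-one | COCOc1ccc(cc1)-c1coc2cc(OC)c(CC=C(C)C)c(O)c2c1=O | intermediate
18 | gancaonin G | COc1cc2occ(-c3ccc(O)cc3)c(=O)c2c(O)c1CC=C(C)C | target

**Step count**

Total steps: 7. Longest linear sequence: 6 steps (steps 1, 2, 3, 5, 6, 7, from 1); step 4 is a one-step side branch.

**Steps most likely to fail**

1. Step 5 (the labelled step). The delocalised dienolate may be acylated too slowly by an unactivated, enolisable ester, so that proton transfer and self-condensation compete. The monoanion of 14 may also close through oxygen on the ring ester instead of through C6.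
Fallback with known chemistry, ring A brought in preformed; it sets out from 1 and comes back at 17.
   - 1 is condensed with benzene-1,3,5-triol in BF3·OEt2 at 80 °C (Friedel–Crafts acylation) to the deoxybenzoin 2-(4-hydroxyphenyl)-1-(2,4,6-trihydroxyphenyl)ethanone F1.
   - F1 is closed in the same flask with DMF and MsCl to genistein F2.
   - One equivalent each of K2CO3 and MeI in acetone should methylate the most acidic 7-hydroxyl to prunetin F3.
   - MOMCl with iPr2NEt protects the 4'-phenol to 5-hydroxy-7-methoxy-3-[4-(methoxymethoxy)phenyl]chromen-4-one F4, the chelated 5-hydroxyl staying free.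
   - Allyl bromide with K2CO3 in DMF at 60 °C gives the ether 7-methoxy-3-[4-(methoxymethoxy)phenyl]-5-(prop-2-enyloxy)chromen-4-one F5.
   - Aromatic Claisen rearrangement in N,N-diethylaniline at 190 °C moves the allyl group to C6, the only free ortho position, to give 5-hydroxy-7-methoxy-3-[4-(methoxymethoxy)phenyl]-6-(prop-2-enyl)chromen-4-one F6.
   - Cross-metathesis of F6 with 2-methylbut-2-ene and second-generation Grubbs catalyst in CH2Cl2 at 40 °C turns allyl into prenyl and gives 17.

2. Step 3. Aminomethylenation may take place at the acetyl methyl group instead of the benzylic methylene, the acetal may O-methylate the enolised tricarbonyl, or a second condensation may occur at the acidic 2-methyl group of the product.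
Fallback that attaches the aryl group last; it sets out from 4 and comes back at 8.
   - The magnesium enolate of 4 (MgCl2, pyridine, CH2Cl2) is C-acylated with (E)-3-ethoxyacryloyl chloride to methyl 2-acetyl-5-ethoxy-3-oxopent-4-enoate F7.
   - With catalytic TsOH in toluene at 60 °C F7 closes, with loss of ethanol, to methyl 2-methyl-4-oxo-4H-pyran-3-carboxylate F8.
   - Addition of Br2 in CH2Cl2 at 0 °C followed by elimination with Et3N gives methyl 5-bromo-2-methyl-4-oxo-4H-pyran-3-carboxylate F9.
   - Suzuki coupling of F9 with 4-(methoxymethoxy)phenylboronic acid (Pd(PPh3)4, K3PO4, 1,4-dioxane, 90 °C) gives 8.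

3. Step 7. During the acetal cleavage the protonated prenyl double bond may be captured by the neighbouring 5-hydroxyl (ring closure to a chroman) or by methanol.
Fallback that avoids Brønsted acid; it sets out from 17 and comes back at 18.
   - TMSOTf with 2,2'-bipyridyl in CH3CN at 0 °C should convert the aryl methoxymethyl ether into the silyl ether 5-hydroxy-7-methoxy-6-(3-methylbut-2-enyl)-3-[4-(trimethylsilyloxy)phenyl]chromen-4-one F10 under buffered, non-protic conditions.
   - Addition of water then hydrolyses F10 to 18.

**Further compounds**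

F1 | step 5 | 2-(4-hydroxyphenyl)-1-(2,4,6-trihydroxyphenyl)ethanone | O=C(Cc1ccc(O)cc1)c1c(O)cc(O)cc1O
F2 | step 5 | genistein | O=c1c(-c2ccc(O)cc2)coc2cc(O)cc(O)c12
F3 | step 5 | prunetin | COc1cc(O)c2c(c1)occ(-c1ccc(O)cc1)c2=O
F4 | step 5 | 5-hydroxy-7-methoxy-3-[4-(methoxymethoxy)phenyl]chromen-4-one | COCOc1ccc(cc1)-c1coc2cc(OC)cc(O)c2c1=O
F5 | step 5 | 7-methoxy-3-[4-(methoxymethoxy)phenyl]-5-(prop-2-enyloxy)chromen-4-one | COCOc1ccc(cc1)-c1coc2cc(OC)cc(OCC=C)c2c1=O
F6 | step 5 | 5-hydroxy-7-methoxy-3-[4-(methoxymethoxy)phenyl]-6-(prop-2-enyl)chromen-4-one | COCOc1ccc(cc1)-c1coc2cc(OC)c(CC=C)c(O)c2c1=O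
F7 | step 3 | methyl 2-acetyl-5-ethoxy-3-oxopent-4-enoate | CCO/C=C/C(=O)C(C(C)=O)C(=O)OC
F8 | step 3 | methyl 2-methyl-4-oxo-4H-pyran-3-carboxylate | COC(=O)c1c(C)occc1=O
F9 | step 3 | methyl 5-bromo-2-methyl-4-oxo-4H-pyran-3-carboxylate | COC(=O)c1c(C)occ(Br)c1=O
F10 | step 7 | 5-hydroxy-7-methoxy-6-(3-methylbut-2-enyl)-3-[4-(trimethylsilyloxy)phenyl]chromen-4-one | COc1cc2occ(-c3ccc(O[Si](C)(C)C)cc3)c(=O)c2c(O)c1CC=C(C)C
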